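Remark: the side chain is read as unbranched pentacosyl (25 carbons). Chromone numbering (O1, C2, C3, C4, C4a, C5 to C8, C8a) is used for atoms throughout, also for the carbons of precursors that later become these atoms.

## Analysis of the target

Compound 17 is 5,7-dihydroxy-2-pentacosyl-4H-chromen-4-one: a benzenoid ring A (C4a, C5, C6, C7, C8, C8a) fused along C4a–C8a to a 4-pyranone ring C (O1, C2, C3, C4, C4a, C8a), with hydroxyls at C5 and C7 and a straight C25 chain at C2. There is no stereocentre and no configured double bond, so nothing stereochemical has to be controlled. The sensitive groups are the pyranone, a vinylogous ester that hydroxide or alkoxide can open at C2, and the two phenols, of which the C5 hydroxyl is hydrogen-bonded to the C4 carbonyl and the C7 hydroxyl is a vinylogous acid. The difficulty is not complexity but the placing of two oxygens meta to each other on ring A with C6 and C8 unsubstituted, together with the handling of waxy intermediates that dissolve poorly in cold or polar media. The strategy rests on two features of ring A. First, a ketene carbonyl carbon (C5) joined through an alkyne CH (C6) to an ynol ether carbon (C7) gives exactly this 1,3-dioxygenation. Second, C8a has only O1 and C4a as ring neighbours, so a chain attached at C8a can close a six-membered ring only onto C4a. Ring A can therefore be grown onto a preformed pyranone that already carries the chain.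

## Retrosynthetic reasoning

**17 to 16.** The O–ethyl bond at C7 is cut, giving 7-ethoxy-5-hydroxy-2-pentacosyl-4H-chromen-4-one (16). The alkyne used in the ring-forming step brings its oxygen as an ether, so one ether cleavage at the end is the price. The C5 hydroxyl needs no protection because it is chelated to the C4 carbonyl. The forward reaction must cleave an aryl ethyl ether without touching the pyranone.

**16 to 10 and 11.** Ring A is taken apart at C5–C6, C7–C8 and C4a–C5. The C8–C8a bond is traced back to the bond between C8a and the ketone carbon of 2-(diazoacetyl)-6-pentacosyl-4H-pyran-4-one (10), because a 1,2-shift moves C8a from that carbon to the diazo carbon. The two-carbon partner is ethoxyacetylene (11). The cut is placed here because the meta oxygens are the signature of a ketene joined to an ynol ether, and because closure from C8a can go only to C4a. Four of the six ring A atoms then come from two small pieces, and the remaining pyranone is simple. The forward reaction runs through ketene 12, cyclobutenone 13, dienylketene 14 and dienone 15 without isolation.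

**10 to 8.** The bond between the ketone carbon (future C5) and the diazo carbon (future C8) is cut. This leads to 4-oxo-6-pentacosyl-4H-pyran-2-carboxylic acid (8), activated as its chloride 9. Acylation of a diazoalkane is the shortest reliable entry to a terminal diazoketone. The forward step must activate the acid without attacking the pyranone carbonyl.

**8 to 6.** The ring bond from O1 to an enol ether carbon of the pyranone is cut and the acid is taken back to its ethyl ester 7. This gives the open chain ethyl 2,4,6-trioxohentriacontanoate (6). Cyclodehydration of a 1,3,5-tricarbonyl chain is the classical route to 4-pyranones. Under acid it can be merged with ester hydrolysis, which keeps base away from the ring.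

**6 to 4 and 5.** The C4a–C8a bond is cut. The methyl carbon of nonacosane-2,4-dione (4) becomes C4a, and the two carbons of diethyl oxalate (5) become C8a and C5. The forward reaction has to acylate the less hindered terminal position of the diketone dianion once, and once only.

**4 to 3 and 2.** The bond between the first and second carbon of the side chain is cut. Acetylacetone (3) then supplies C4a, C4, C3, C2 and the first chain carbon, and 1-bromotetracosane (2) supplies the other 24. An even-numbered C24 electrophile is available, whereas an odd-numbered C25 one is not. The forward reaction is a terminal alkylation of the acetylacetone dianion.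

**2 to 1.** The C–Br bond is traced back to the C–O bond of 1-tetracosanol (1), which is an article of commerce.

## Alternatives that were turned down

Alternative 1: aryne insertion into an alkynoic acid.

- Disconnection: O1–C8a and C4a–C4. Ring A is bought as an aryne precursor, and C2, C3 and C4 arrive with the chain as an alkynoic acid.
- Forward key step: CsF would release 3,5-dimethoxybenzyne A4 from 3,5-dimethoxy-2-(trimethylsilyl)phenyl trifluoromethanesulfonate A3. The carboxylate of octacos-2-ynoic acid A2 would add to A4 at the aryne carbon remote from the flanking methoxy group. The aryl anion left next to that methoxy group would then attack the acyl carbon. The net insertion of A4 into the C–O bond of A2 would give 1-(2-hydroxy-4,6-dimethoxyphenyl)octacos-2-yn-1-one A1.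
- For it: it is convergent. The distortion of the 3-alkoxyaryne A4 fixes the regiochemistry. All oxygens of ring A are present from the start, and A1 is one conjugate addition away from the chromone.
- Against it: the key step closes no ring, so a separate O1–C2 closure of A1 and two demethylations must follow. A3 needs several steps from a phenol. A2 needs either an odd-numbered C25 electrophile or a build-up from 2 and a three-carbon alkyne piece. Protonation of the aryl anion formed from A4 competes with the acyl shift and would end in an aryl ester. The ynone of A1 is exposed to fluoride and carboxylate.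
- Comparison: Alternative 1 is stronger in convergence and in using only polar reactions, with no diazo compound and no light. In exchange, the chosen route forms the bonds of ring A and closes it in one operation, delivers the C5 hydroxyl free, leaves one ether to cleave, and starts from bulk acyclic chemicals. Once A2 and A3 are counted, Alternative 1 is not shorter.

Alternative 2: tandem C-acylation and fluoride displacement.

- Disconnection: C3–C4 and O1–C8a.
- Forward key step: heptacosan-2-one A6 would be deprotonated at its methyl group under kinetic control, and the lithium enolate would be acylated on carbon by 2,4,6-trifluorobenzoyl chloride A7. The enolate oxygen of the resulting 1,3-diketone would then displace one ortho fluoride. This closes the pyranone in the same flask and gives 5,7-difluoro-2-pentacosylchromone A5.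
- For it: A7 is commercial. Its two ortho fluorines are equivalent, so there is no regiochemical question. The route to A5 is short and uses only scalable polar steps.
- Against it: A6 has to be made from the same C24 electrophile 2. Acid chlorides such as A7 partly O-acylate ketone enolates, and the acidic diketone consumes a second equivalent of the valuable enolate of A6. The main weakness is that A5 still lacks both hydroxyls. Each C–F bond of A5 must be replaced by an oxygen nucleophile under basic conditions, on a chromone whose C2 is open to conjugate attack and ring opening. The second displacement is also slowed by the first alkoxy group.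
- Comparison: Alternative 2 is stronger on step count to the bicyclic core and on operational simplicity. In exchange, the chosen route introduces both ring A oxygens at the right oxidation level while the ring forms, under neutral conditions, and no strong nucleophile ever meets the finished chromone.

Alternative 3: formyl C–H activation with a sulfoxonium ylide.

- Disconnection: C3–C4 and O1–C2.
- Forward key step: with [Cp*RhCl2]2 (trivalent rhodium), the hydroxyl group of 2-hydroxy-4,6-dimethoxybenzaldehyde A9 would direct metalation of the formyl C–H bond. The acylrhodium species would take up the carbene from 1-[dimethyl(oxo)-λ6-sulfanylidene]heptacosan-2-one A10 and form C3–C4. The hydroxyaryl 1,3-diketone would then cyclodehydrate to 5,7-dimethoxy-2-pentacosylchromone A8.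
- For it: A9 is commercial. A10 would come from hexacosanoic acid A11 by activation and one acylation. The key step builds the pyranone of A8 in one operation, and only a double demethylation of A8 remains.
- Against it: A11 is a costly fine chemical, or else must be made from 2 by a two-carbon homologation. A precious-metal catalyst is needed. The C6 methoxy group of A9 crowds the acylrhodium centre, and an electron-rich acylrhodium can lose CO. Two ethers of A8 have to be cleaved.
- Comparison: on step count and probably on dependability, Alternative 3 is the stronger route. In exchange, the chosen strategy needs no transition metal and no C26 acid such as A11, frees the C5 hydroxyl from the outset instead of carrying it as a methyl ether as in A8, and builds ring A from parts. The alkyne partner can then be varied to change C6 and C7.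

Key step: step 6

## Route

Step 1
Reactants: 1 1-tetracosanol
Product: 2 1-bromotetracosane
Conditions: CBr4, PPh3, CH2Cl2/THF, rt
Reagents that add atoms: carbon tetrabromide, BrC(Br)(Br)Br
Why: Appel reaction; the alkoxyphosphonium ion of the primary alcohol is displaced by bromide in an SN2 step, and nothing else in the molecule can react.

Step 2
Reactants: 3 acetylacetone (pentane-2,4-dione), 2 1-bromotetracosane
Product: 4 nonacosane-2,4-dione
Conditions: 3 (2 equiv), NaH, THF, 0 °C; n-BuLi, 0 °C; then 2, THF, 0 °C to rt; aq HCl
Reagents that add atoms: none
Why: NaH removes the central proton of 3 and n-BuLi a terminal one; the dianion reacts with the primary bromide only at its more basic terminal carbon (Hauser–Harris γ-alkylation of a β-diketone dianion), and the excess of cheap dianion suppresses a second alkylation.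

Step 3
Reactants: 4 nonacosane-2,4-dione, 5 diethyl oxalate
Product: 6 ethyl 2,4,6-trioxohentriacontanoate
Conditions: LiN(i-Pr)2 (LDA, 3 equiv), THF, 0 °C; then 5 (1.5 equiv), −78 °C to 0 °C; cold aq HCl
Reagents that add atoms: none
Why: The second deprotonation of 4 takes place at the methyl group and not at the more hindered C5 methylene, and the terminal carbanion is acylated by one ester group of 5, whose tetrahedral adduct persists in the cold and blocks a second addition (Claisen-type acylation of a β-diketone dianion, as in the Harris triketone synthesis). The third equivalent of base takes up the acidic proton of the product so that it does not quench unreacted dianion.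

Step 4
Reactants: 6 ethyl 2,4,6-trioxohentriacontanoate
Product: 8 4-oxo-6-pentacosyl-4H-pyran-2-carboxylic acid, via ethyl 4-oxo-6-pentacosyl-4H-pyran-2-carboxylate 7 (not isolated)
Conditions: AcOH, concentrated HCl, 100 °C
Reagents that add atoms: water, O
Why: In hot acid the enol oxygen at C6 of 6 adds to the C2 keto group and water is lost, the standard cyclodehydration of a 1,3,5-tricarbonyl chain to a 4-pyranone (as in the chelidonic acid synthesis). The same medium hydrolyses the ester of 7 by acid-catalysed acyl–oxygen cleavage, which avoids aqueous base that would open the pyranone.

Step 5
Reactants: 8 4-oxo-6-pentacosyl-4H-pyran-2-carboxylic acid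
Product: 10 2-(diazoacetyl)-6-pentacosyl-4H-pyran-4-one, via 4-oxo-6-pentacosyl-4H-pyran-2-carbonyl chloride 9 (not isolated)
Conditions: (COCl)2, catalytic DMF, CH2Cl2, 0 °C to rt; evaporate; CH2N2 (3 equiv, ethereal solution), THF/Et2O, 0 °C
Reagents that add atoms: diazomethane, C=[N+]=[N-]
Why: DMF-catalysed chlorination gives acid chloride 9, which has no α-hydrogen and so cannot form a ketene, and diazomethane is C-acylated by it (first stage of the Arndt–Eistert sequence). The excess diazomethane consumes the HCl released, which prevents conversion of 10 into a chloromethyl ketone.

Step 6
Reactants: 10 2-(diazoacetyl)-6-pentacosyl-4H-pyran-4-one, 11 ethoxyacetylene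
Product: 16 7-ethoxy-5-hydroxy-2-pentacosyl-4H-chromen-4-one, via pyranonylketene 12 (not isolated), via 3-ethoxy-4-pyranonylcyclobutenone 13 (not isolated), via dienylketene 14 (not isolated), via 4aH-chromene-4,5-dione 15 (not isolated)
Conditions: 11 (3 equiv), ClCH2CH2Cl (degassed), hν (medium-pressure Hg lamp, Pyrex filter, >300 nm), rt; evaporate excess 11; ClCH2CH2Cl, 80 °C, dark
Reagents that add atoms: none
Why: Light above 300 nm excites the diazoketone chromophore of 10, N2 is lost, and the pyranonyl group shifts from the carbonyl carbon (future C5) to the former diazo carbon (future C8) in a photochemical Wolff rearrangement that gives ketene 12. The nucleophilic CH terminus of 11 attacks the ketene carbonyl carbon and the [2+2] cycloaddition forms C5–C6 and C7–C8, so cyclobutenone 13 carries the ethoxy group on the future C7. On heating, 13 opens reversibly by a four-electron conrotatory process to dienylketene 14, and because the opening is reversible the material funnels through the isomer in which the pyranonyl group lies cis to the ketene. Ring A is then closed by a thermal six-electron disrotatory electrocyclization in which the ketene carbon bonds to the pyranone carbon next to C8a (C4a–C5), and the resulting dienone 15 enolizes at once because its C4a hydrogen sits between two carbonyl groups. The closest known reaction type is the Danheiser benzannulation in its photochemical diazoketone form, which has been run with aryl, heteroaryl and alkenyl diazoketones and alkoxyalkynes. The step needs regioselectivity in the cycloaddition, which the polarization of the ynol ether secures, and site selectivity in the closure, which is secured because C8a has O1 as its only other ring neighbour. It also needs chemoselectivity for the diazoketone over the pyranone chromophore, which the Pyrex cut-off and the removal of excess 11 before heating are meant to secure. No stereocentre is set, since C8 of 13 and C4a of 15 both become trigonal in 16.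

Step 7
Reactants: 16 7-ethoxy-5-hydroxy-2-pentacosyl-4H-chromen-4-one
Product: 17 5,7-dihydroxy-2-pentacosyl-4H-chromen-4-one
Conditions: BBr3 (4 equiv), CH2Cl2, 0 °C to rt; then MeOH, H2O
Reagents that add atoms: none
Why: BBr3 coordinates the ether oxygen and bromide attacks the ethyl group by SN2 (Lewis acid cleavage of an aryl alkyl ether). The chelated C5 hydroxyl, the pyranone ring and the saturated chain are inert to the reagent, and hydrolysis of the aryl borate releases 17.

## Compound list

1 | 1-tetracosanol | CCCCCCCCCCCCCCCCCCCCCCCCO | starting material
2 | 1-bromotetracosane | CCCCCCCCCCCCCCCCCCCCCCCCBr | intermediate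
3 | acetylacetone (pentane-2,4-dione) | CC(=O)CC(C)=O | starting material
4 | nonacosane-2,4-dione | CCCCCCCCCCCCCCCCCCCCCCCCCC(=O)CC(C)=O | intermediate
5 | diethyl oxalate | CCOC(=O)C(=O)OCC | starting material
6 | ethyl 2,4,6-trioxohentriacontanoate | CCCCCCCCCCCCCCCCCCCCCCCCCC(=O)CC(=O)CC(=O)C(=O)OCC | intermediate
7 | ethyl 4-oxo-6-pentacosyl-4H-pyran-2-carboxylate | CCCCCCCCCCCCCCCCCCCCCCCCCc1cc(=O)cc(C(=O)OCC)o1 | intermediate
8 | 4-oxo-6-pentacosyl-4H-pyran-2-carboxylic acid | CCCCCCCCCCCCCCCCCCCCCCCCCc1cc(=O)cc(C(=O)O)o1 | intermediate
9 | 4-oxo-6-pentacosyl-4H-pyran-2-carbonyl chloride | CCCCCCCCCCCCCCCCCCCCCCCCCc1cc(=O)cc(C(Cl)=O)o1 | intermediate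
10 | 2-(diazoacetyl)-6-pentacosyl-4H-pyran-4-one | CCCCCCCCCCCCCCCCCCCCCCCCCc1cc(=O)cc(C(=O)C=[N+]=[N-])o1 | intermediate
11 | ethoxyacetylene (ethoxyethyne) | C#COCC | starting material
12 | (4-oxo-6-pentacosyl-4H-pyran-2-yl)ketene | CCCCCCCCCCCCCCCCCCCCCCCCCc1cc(=O)cc(C=C=O)o1 | intermediate
13 | 3-ethoxy-4-(4-oxo-6-pentacosyl-4H-pyran-2-yl)cyclobut-2-en-1-one (racemic) | CCCCCCCCCCCCCCCCCCCCCCCCCc1cc(=O)cc(C2C(=O)C=C2OCC)o1 | intermediate
14 | (3E)-3-ethoxy-4-(4-oxo-6-pentacosyl-4H-pyran-2-yl)buta-1,3-dien-1-one (pyranonyl cis to the ketene carbon) | CCCCCCCCCCCCCCCCCCCCCCCCCc1cc(=O)cc(/C=C(OCC)\C=C=O)o1 | intermediate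
15 | 7-ethoxy-2-pentacosyl-4aH-chromene-4,5-dione (racemic) | CCCCCCCCCCCCCCCCCCCCCCCCCC1=CC(=O)C2C(=O)C=C(OCC)C=C2O1 | intermediate
16 | 7-ethoxy-5-hydroxy-2-pentacosyl-4H-chromen-4-one | CCCCCCCCCCCCCCCCCCCCCCCCCc1cc(=O)c2c(O)cc(OCC)cc2o1 | intermediate
17 | 5,7-dihydroxy-2-pentacosyl-4H-chromen-4-one | CCCCCCCCCCCCCCCCCCCCCCCCCc1cc(=O)c2c(O)cc(O)cc2o1 | target

## Step count and least certain steps

Total step count: 7. Longest linear sequence: 7 steps (1, 2, 4, 6, 8, 10, 16, 17); compounds 3, 5 and 11 enter as purchased reagents.

**Step 6 (key step).**
- What may go wrong: light may be absorbed by the pyranone or by the chromone product, leading to photodimerization or ring rearrangement. The ketocarbene may escape the Wolff shift and add to the alkyne. Diazoketone and ynol ether may undergo a dark dipolar cycloaddition. The phenol formed may be acylated by ketene still present. A brief K2CO3/MeOH treatment of the crude product would reverse the last of these.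
- Fallback: it sets out from 10 and comes back at 16. The ketene is generated without light. Arndt–Eistert homologation of 10 (catalytic PhCO2Ag, Et3N, aqueous dioxane, dark) should give (4-oxo-6-pentacosyl-4H-pyran-2-yl)acetic acid F1. (COCl)2 would convert F1 into (4-oxo-6-pentacosyl-4H-pyran-2-yl)acetyl chloride F2. Dehydrochlorination of F2 with Et3N in the presence of 11 would generate ketene 12 thermally and intercept it as cyclobutenone 13. Cyclobutenone 13 would then be isolated and heated in toluene to give 16.

**Step 3.**
- What may go wrong: proton transfer from the acidic product to unreacted dianion may stall the conversion. Deprotonation may occur partly at the C5 methylene. Both ester groups of the oxalate may react. The lithium salts of the waxy diketone may precipitate in the cold. If the basic mixture is allowed to warm, aldol closure of the chain methylene onto the C2 keto group may give a resorcinol ester.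
- Fallback: it sets out from 3, 5 and 2 and comes back at 6. The order of the two bond formations is reversed. Claisen condensation of 3 with 5 (NaOEt, EtOH), which parallels the second acylation of the chelidonic acid synthesis, should give ethyl 2,4,6-trioxoheptanoate F3. The trianion of F3 (LiN(i-Pr)2, 3 equiv, THF) would then be alkylated at its terminal methyl carbon with 2 to give 6.

**Step 5.**
- What may go wrong: the chlorinating reagent may attack the nucleophilic pyranone carbonyl oxygen and form a chloropyrylium salt. Excess diazomethane may add as a dipole to the acyl-activated ring double bond. Insufficient diazomethane would allow HCl to convert the diazoketone into a chloromethyl ketone.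
- Fallback: it sets out from 8 and comes back at 10. No chlorinating reagent is used. Isobutyl chloroformate and N-methylmorpholine in THF at −15 °C would convert 8 into isobutyl (4-oxo-6-pentacosyl-4H-pyran-2-carbonyl) carbonate F4. This mixed anhydride acylates diazomethane in the same flask to give 10.

**Step 7.**
- What may go wrong: the dealkylation may be incomplete. The C5 hydroxyl and C4 carbonyl chelate and sequester the boron reagent. The C7 oxygen is a weak Lewis base because it is conjugated to the C4 carbonyl. An ethyl group is displaced more slowly than a methyl group, and the substrate dissolves poorly in cold CH2Cl2.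
- Fallback: it sets out from 10 and comes back at 17. The ether is chosen so that it leaves by ionization. Under the conditions of step 6, with tert-butoxyacetylene in place of 11, 10 should give 7-tert-butoxy-5-hydroxy-2-pentacosyl-4H-chromen-4-one F5. CF3CO2H in CH2Cl2 at rt would cleave F5 to 17. If the tert-butyl group is lost earlier, during the thermal stage, the end point is the same.

## Further compounds

F1 | step 6 | (4-oxo-6-pentacosyl-4H-pyran-2-yl)acetic acid | CCCCCCCCCCCCCCCCCCCCCCCCCc1cc(=O)cc(CC(=O)O)o1
F2 | step 6 | (4-oxo-6-pentacosyl-4H-pyran-2-yl)acetyl chloride | CCCCCCCCCCCCCCCCCCCCCCCCCc1cc(=O)cc(CC(Cl)=O)o1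
F3 | step 3 | ethyl 2,4,6-trioxoheptanoate | CC(=O)CC(=O)CC(=O)C(=O)OCC
F4 | step 5 | isobutyl (4-oxo-6-pentacosyl-4H-pyran-2-carbonyl) carbonate | CCCCCCCCCCCCCCCCCCCCCCCCCc1cc(=O)cc(C(=O)OC(=O)OCC(C)C)o1
F5 | step 7 | 7-tert-butoxy-5-hydroxy-2-pentacosyl-4H-chromen-4-one | CCCCCCCCCCCCCCCCCCCCCCCCCc1cc(=O)c2c(O)cc(OC(C)(C)C)cc2o1
A1 | alternative 1 | 1-(2-hydroxy-4,6-dimethoxyphenyl)octacos-2-yn-1-one | CCCCCCCCCCCCCCCCCCCCCCCCCC#CC(=O)c1c(O)cc(OC)cc1OC
A2 | alternative 1 | octacos-2-ynoic acid | CCCCCCCCCCCCCCCCCCCCCCCCCC#CC(=O)O
A3 | alternative 1 | 3,5-dimethoxy-2-(trimethylsilyl)phenyl trifluoromethanesulfonate | COc1cc(OC)c([Si](C)(C)C)c(OS(=O)(=O)C(F)(F)F)c1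
A4 | alternative 1 | 3,5-dimethoxybenzyne | COC1=CC(OC)=CC#C1
A5 | alternative 2 | 5,7-difluoro-2-pentacosylchromone | CCCCCCCCCCCCCCCCCCCCCCCCCc1cc(=O)c2c(F)cc(F)cc2o1
A6 | alternative 2 | heptacosan-2-one | CCCCCCCCCCCCCCCCCCCCCCCCCC(C)=O
A7 | alternative 2 | 2,4,6-trifluorobenzoyl chloride | O=C(Cl)c1c(F)cc(F)cc1F
A8 | alternative 3 | 5,7-dimethoxy-2-pentacosylchromone | CCCCCCCCCCCCCCCCCCCCCCCCCc1cc(=O)c2c(OC)cc(OC)cc2o1
A9 | alternative 3 | 2-hydroxy-4,6-dimethoxybenzaldehyde | COc1cc(O)c(C=O)c(OC)c1
A10 | alternative 3 | 1-[dimethyl(oxo)-λ6-sulfanylidene]heptacosan-2-one | CCCCCCCCCCCCCCCCCCCCCCCCCC(=O)C=S(C)(C)=O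
A11 | alternative 3 | hexacosanoic acid | CCCCCCCCCCCCCCCCCCCCCCCCCC(=O)O
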